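**Plan**
- Cuts: (i) C4 is shifted back from C4a to C8a. This shrinks the dihydropyran ring (O1, C2, C3, C4, C4a, C8a) to the oxolane ring of a 1-oxaspiro[4.5]deca-6,9-dien-8-one. (ii) The spiro C–O1 bond is cut. (iii) The aryl–C4 bond is cut.
- Enabling feature: O1 on C8a lies para to the C6 hydroxyl and C4 sits on the neighbouring C4a. Of the two carbons flanking C8a, only C4a bears no methyl (C8 does). This is the exact imprint of a dienone–phenol 1,2-shift in a p-quinol ether.
- Forward: the all-E C20 chain is bought as geranylgeraniol and turned into (R)-geranyllinalool. Its vinyl group is joined to C4 of 2,5-dimethylphenol by hydroboration/Suzuki coupling. The oxolane ring is closed by oxidative dearomatisation, and the last step expands it to the chroman, restoring the arene and the 6-OH in one isomerisation.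
- Stereochemistry: C2 (R) comes from a Sharpless epoxidation with D-(−)-tartrate, and its C–O bond is never broken afterwards. The uncontrolled spiro centre is erased in the key step, so both epimers converge. The E-alkenes come with the starting material.

Key step: step 8

Assumption: commercial geranylgeraniol is taken as the all-E isomer, and the two C5 epimers of spirodienone 10 are carried on together.

**Step 1**
Reactants: 1 (2E,6E,10E)-geranylgeraniol
Product: 2 (2R,3R)-2,3-epoxygeranylgeraniol
Conditions: Ti(OiPr)4 (5 mol %), D-(−)-diethyl tartrate (6 mol %), t-BuOOH (decane), 4 Å MS, CH2Cl2, −20 °C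
Reagents that add atoms: tert-butyl hydroperoxide, CC(C)(C)OO
Why: In the Sharpless asymmetric epoxidation the titanium–tartrate complex binds the allylic OH, so only the C2=C3 alkene of the four should react, and D-(−)-tartrate should give the (2R,3R) epoxide, the mirror-image series of the (2S,3S) epoxides that L-(+)-tartrate gives with geraniol-type E-allylic alcohols.

**Step 2**
Reactants: 2 (2R,3R)-2,3-epoxygeranylgeraniol
Product: 3 (2S,3R)-2-(iodomethyl)-3-methyl-3-[(3E,7E)-4,8,12-trimethyltrideca-3,7,11-trienyl]oxirane
Conditions: I2, PPh3, imidazole, Et2O/MeCN, 0 °C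
Reagents that add atoms: iodine, II
Why: In this Appel-type iodination the primary OH is activated as an oxyphosphonium ion and displaced by iodide at C1 under imidazole buffering, so neither epoxide carbon is touched (the C2 descriptor changes by CIP rank only).

**Step 3**
Reactants: 3 epoxy iodide
Product: 4 (R)-geranyllinalool, (3R,6E,10E)-3,7,11,15-tetramethylhexadeca-1,6,10,14-tetraen-3-ol
Conditions: Zn dust, EtOH, 70 °C; aq. NH4Cl work-up
Reagents that add atoms: none
Why: In this zinc-mediated reductive β-elimination of a 2,3-epoxy iodide, zinc inserts into the C–I bond and the organozinc expels the oxygen from C2 only, so the C3–O bond and its configuration are kept in the tertiary allylic alcohol.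

**Step 4**
Reactants: 5 4-bromo-2,5-dimethylphenol
Product: 6 (4-bromo-2,5-dimethylphenoxy)triisopropylsilane
Conditions: TIPSCl, imidazole, DMF, rt
Reagents that add atoms: triisopropylsilyl chloride, CC(C)[Si](Cl)(C(C)C)C(C)C
Why: Standard O-silylation of a phenol gives a TIPS ether, chosen because aryl TIPS ethers should survive the aqueous phosphate base of the coupling.

**Step 5**
Reactants: 4 (R)-geranyllinalool; 6 (4-bromo-2,5-dimethylphenoxy)triisopropylsilane
Product: 8 (3R,6E,10E)-1-[2,5-dimethyl-4-(triisopropylsilyloxy)phenyl]-3,7,11,15-tetramethylhexadeca-6,10,14-trien-3-ol, via alkylborane 7 (not isolated)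
Conditions: 9-BBN (1.5 equiv), THF, 0 °C → rt; then 6, Pd(OAc)2 (3 mol %), SPhos (6 mol %), K3PO4, H2O, THF, 60 °C
Reagents that add atoms: none
Why: 9-BBN hydroborates the monosubstituted vinyl group far faster than the three trisubstituted alkenes and places boron on the terminal carbon, and the primary B-alkyl-9-BBN then couples with the aryl bromide in a B-alkyl Suzuki–Miyaura reaction that leaves the carbinol centre untouched.

**Step 6**
Reactants: 8 TIPS-protected aryl tertiary alcohol
Product: 9 4-[(3R,6E,10E)-3-hydroxy-3,7,11,15-tetramethylhexadeca-6,10,14-trienyl]-2,5-dimethylphenol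
Conditions: TBAF, THF, 0 °C; aq. work-up
Reagents that add atoms: none
Why: Fluoride-driven cleavage of the aryl silyl ether is fast at 0 °C and should not affect the tertiary alcohol or the alkenes.

**Step 7**
Reactants: 9 free phenol
Product: 10 (2R)-2,6,9-trimethyl-2-[(3E,7E)-4,8,12-trimethyltrideca-3,7,11-trienyl]-1-oxaspiro[4.5]deca-6,9-dien-8-one (both C5 epimers)
Conditions: PhI(OAc)2 (1.1 equiv), (CF3)2CHOH/CH2Cl2, 0 °C
Reagents that add atoms: none
Why: In this hypervalent-iodine oxidative dearomatisation of a 4-alkylphenol, ligand exchange at I(III) and loss of PhI make the para carbon electrophilic, the tethered tertiary OH should capture it in a 5-exo mode ahead of any remote alkene, and the new spiro centre C5 is not controlled, which is harmless because step 8 erases it.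

**Step 8**
Reactants: 10 spirodienone (both C5 epimers)
Product: 11 (R)-β-tocotrienol
Conditions: BF3·OEt2 (0.2 equiv), 2,6-di-tert-butyl-4-methylpyridine (0.05 equiv), CH2Cl2, −40 → 0 °C, argon
Reagents that add atoms: none
Why: BF3 binds the dienone oxygen of 10 and turns the ring into an oxygen-substituted pentadienyl cation with charge on C6 and C10, the ring CH2 C4 then shifts from the spiro carbon C5 to C10, the charge settles on C5 as an oxocarbenium ion held by O1, and loss of H-10 restores the arene and frees the catalyst. This is the dienone–phenol rearrangement of a p-quinol ether, the reaction type by which Lewis acids convert 1-oxaspiro[4.5]deca-6,9-dien-8-ones into chroman-6-ols. No ring is closed from an open chain: the five-membered oxolane (O1, C2, C3, C4, C5) takes up dienone carbon C10 through the 1,2-shift and becomes the six-membered dihydropyran (O1, C2, C3, C4, C4a, C8a), a one-carbon ring expansion. No stereocentre is made: none of the four bonds at C2 takes part, so the R configuration set in step 1 is kept, and C5 becomes planar, so both spiro epimers converge on one product. The step needs carbon over oxygen migration, secured because only the carbon shift leaves a cation stabilised by O1, and migration to C10 over C6, secured because C6 carries a methyl group and a shift to it is a reversible dead end with no proton to lose. It also needs activation of the carbonyl group in preference to protonation of the three trisubstituted alkenes or ionisation of the tertiary C2–O1 bond, which the catalytic Lewis acid, the low temperature and the hindered pyridine as proton buffer should secure.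

**Compound list**
1 | (2E,6E,10E)-geranylgeraniol | CC(C)=CCC/C(C)=C/CC/C(C)=C/CC/C(C)=C/CO | starting material
2 | (2R,3R)-2,3-epoxygeranylgeraniol | CC(C)=CCC/C(C)=C/CC/C(C)=C/CC[C@@]1(C)O[C@@H]1CO | intermediate
3 | (2S,3R)-2-(iodomethyl)-3-methyl-3-[(3E,7E)-4,8,12-trimethyltrideca-3,7,11-trienyl]oxirane | CC(C)=CCC/C(C)=C/CC/C(C)=C/CC[C@@]1(C)O[C@@H]1CI | intermediate
4 | (R)-geranyllinalool, (3R,6E,10E)-3,7,11,15-tetramethylhexadeca-1,6,10,14-tetraen-3-ol | CC(C)=CCC/C(C)=C/CC/C(C)=C/CC[C@](O)(C)C=C | intermediate
5 | 4-bromo-2,5-dimethylphenol | Cc1cc(Br)c(C)cc1O | starting material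
6 | (4-bromo-2,5-dimethylphenoxy)triisopropylsilane | Cc1cc(Br)c(C)cc1O[Si](C(C)C)(C(C)C)C(C)C | intermediate
7 | (3S,6E,10E)-1-(9-borabicyclo[3.3.1]nonan-9-yl)-3,7,11,15-tetramethylhexadeca-6,10,14-trien-3-ol (same spatial arrangement as 4; descriptor changes by CIP rank only) | CC(C)=CCC/C(C)=C/CC/C(C)=C/CC[C@](O)(C)CCB1C2CCCC1CCC2 | intermediate
8 | (3R,6E,10E)-1-[2,5-dimethyl-4-(triisopropylsilyloxy)phenyl]-3,7,11,15-tetramethylhexadeca-6,10,14-trien-3-ol | CC(C)=CCC/C(C)=C/CC/C(C)=C/CC[C@](O)(C)CCc1cc(C)c(O[Si](C(C)C)(C(C)C)C(C)C)cc1C | intermediate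
9 | 4-[(3R,6E,10E)-3-hydroxy-3,7,11,15-tetramethylhexadeca-6,10,14-trienyl]-2,5-dimethylphenol | CC(C)=CCC/C(C)=C/CC/C(C)=C/CC[C@](O)(C)CCc1cc(C)c(O)cc1C | intermediate
10 | (2R)-2,6,9-trimethyl-2-[(3E,7E)-4,8,12-trimethyltrideca-3,7,11-trienyl]-1-oxaspiro[4.5]deca-6,9-dien-8-one, both C5 epimers | CC(C)=CCC/C(C)=C/CC/C(C)=C/CC[C@]1(C)CCC2(O1)C=C(C)C(=O)C=C2C | intermediate
11 | (R)-β-tocotrienol, (2R)-2,5,8-trimethyl-2-[(3E,7E)-4,8,12-trimethyltrideca-3,7,11-trienyl]chroman-6-ol | CC(C)=CCC/C(C)=C/CC/C(C)=C/CC[C@]1(C)CCc2c(C)c(O)cc(C)c2O1 | target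

**Step count**
Total steps: 8. Longest linear sequence: 7 (steps 1, 2, 3, 5, 6, 7, 8, counted from 1).

**Steps most likely to fail**

**1. Step 8.**
- What may go wrong: proton-initiated cation–olefin cyclisation of the triene, or heterolysis of the tertiary C2–O1 bond with erosion of configuration, may outrun the 1,2-shift.
- Fallback (sets out from 6, returns at 11): the ring expansion is moved ahead of the chain assembly.
- Commercial (R)-(−)-linalool F1 is hydroborated with 9-BBN to the short alkylborane F2. This is coupled with 6 as in step 5 to the short-chain tertiary alcohol F3.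
- TBAF frees the short-chain phenol F4. PhI(OAc)2 closes the short-chain spirodienone F5. BF3·OEt2 or CF3CO2H in CH2Cl2 expands it to the 2-(4-methylpent-3-enyl)chromanol F6, whose single alkene has no partner for a cation–olefin cascade.
- TBSCl/imidazole gives the silyl ether F7. Catalytic SeO2/t-BuOOH oxidises the E-methyl group to the E-allylic alcohol F8. CBr4/PPh3 gives the allylic bromide F9.
- Geranyl phenyl sulfone F10 (from geranyl bromide and PhSO2Na in DMF) is lithiated with n-BuLi and alkylated with F9 to the coupled allylic sulfone F11.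
- PdCl2(dppp)/LiEt3BH removes the sulfonyl group without moving the alkenes and gives O-TBS-β-tocotrienol F12. TBAF then returns to 11.

**2. Step 7.**
- What may go wrong: the electrophilic iodane may attack the trisubstituted alkenes. The oxidised phenol may also lose a benzylic proton to a p-quinone methide, or be captured by solvent before the hindered tertiary OH closes the ring.
- Fallback (sets out from 9, returns at 10): the reagent-based oxidation is given up for electrosynthesis.
- 9 is oxidised by constant-current electrolysis at a glassy-carbon anode with a Pt cathode in an undivided cell, using n-Bu4NBF4, MeCN/(CF3)2CHOH and 2,6-lutidine at 0 °C.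
- The electrode potential then selects the phenol, which is oxidised well below a trisubstituted alkene. No electrophilic oxidant is present in solution. Anodic spirocyclisation of 4-(3-hydroxyalkyl)phenols is a known reaction type. This fallback makes no new compound (F0).

**3. Step 5.**
- What may go wrong: 9-BBN may discriminate incompletely between the vinyl group next to the quaternary carbinol carbon and the other alkenes. Protodeboronation or β-hydride elimination at the alkyl–palladium stage may also compete while oxidative addition into the electron-rich, ortho-methylated bromide is slow.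
- Fallback (sets out from 4 and 6, returns at 8): boron is left out.
- A Mizoroki–Heck reaction of 6 with 4 (Pd(OAc)2, P(o-tol)3, Et3N, DMF, 100 °C) can only eliminate toward the aryl side, because the carbinol carbon is quaternary. It should give the E-styrenyl tertiary alcohol F13.
- Diimide (2-nitrobenzenesulfonyl hydrazide, Et3N, CH2Cl2, rt) should then reduce the 1,2-disubstituted alkene faster than the trisubstituted ones and deliver 8.

**Further compounds**
F1 | step 8 | (R)-(−)-linalool, (3R)-3,7-dimethylocta-1,6-dien-3-ol (commercial input) | CC(C)=CCC[C@](O)(C)C=C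
F2 | step 8 | (3S)-1-(9-borabicyclo[3.3.1]nonan-9-yl)-3,7-dimethyloct-6-en-3-ol (same spatial arrangement as F1) | CC(C)=CCC[C@](O)(C)CCB1C2CCCC1CCC2
F3 | step 8 | (3R)-1-[2,5-dimethyl-4-(triisopropylsilyloxy)phenyl]-3,7-dimethyloct-6-en-3-ol | CC(C)=CCC[C@](O)(C)CCc1cc(C)c(O[Si](C(C)C)(C(C)C)C(C)C)cc1C
F4 | step 8 | 4-[(3R)-3-hydroxy-3,7-dimethyloct-6-enyl]-2,5-dimethylphenol | CC(C)=CCC[C@](O)(C)CCc1cc(C)c(O)cc1C
F5 | step 8 | (2R)-2,6,9-trimethyl-2-(4-methylpent-3-enyl)-1-oxaspiro[4.5]deca-6,9-dien-8-one, both C5 epimers | CC(C)=CCC[C@]1(C)CCC2(O1)C=C(C)C(=O)C=C2C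
F6 | step 8 | (2R)-2,5,8-trimethyl-2-(4-methylpent-3-enyl)chroman-6-ol | CC(C)=CCC[C@]1(C)CCc2c(C)c(O)cc(C)c2O1
F7 | step 8 | tert-butyldimethylsilyl ether of F6 | CC(C)=CCC[C@]1(C)CCc2c(C)c(O[Si](C)(C)C(C)(C)C)cc(C)c2O1
F8 | step 8 | (2E)-5-[(2R)-6-(tert-butyldimethylsilyloxy)-2,5,8-trimethylchroman-2-yl]-2-methylpent-2-en-1-ol | OC/C(C)=C/CC[C@]1(C)CCc2c(C)c(O[Si](C)(C)C(C)(C)C)cc(C)c2O1
F9 | step 8 | (2R)-2-[(3E)-5-bromo-4-methylpent-3-enyl]-6-(tert-butyldimethylsilyloxy)-2,5,8-trimethylchroman | BrC/C(C)=C/CC[C@]1(C)CCc2c(C)c(O[Si](C)(C)C(C)(C)C)cc(C)c2O1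
F10 | step 8 | geranyl phenyl sulfone | CC(C)=CCC/C(C)=C/CS(=O)(=O)c1ccccc1
F11 | step 8 | 6'-(phenylsulfonyl)-O-TBS-β-tocotrienol, both epimers at C6' | CC(C)=CCC/C(C)=C/C(C/C(C)=C/CC[C@]1(C)CCc2c(C)c(O[Si](C)(C)C(C)(C)C)cc(C)c2O1)S(=O)(=O)c1ccccc1
F12 | step 8 | O-TBS-(R)-β-tocotrienol | CC(C)=CCC/C(C)=C/CC/C(C)=C/CC[C@]1(C)CCc2c(C)c(O[Si](C)(C)C(C)(C)C)cc(C)c2O1
F0 | step 7 | none | none
F13 | step 5 | (1E,3R,6E,10E)-1-[2,5-dimethyl-4-(triisopropylsilyloxy)phenyl]-3,7,11,15-tetramethylhexadeca-1,6,10,14-tetraen-3-ol | CC(C)=CCC/C(C)=C/CC/C(C)=C/CC[C@](O)(C)/C=C/c1cc(C)c(O[Si](C(C)C)(C(C)C)C(C)C)cc1C
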